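The route rests on cutting the C4–C4a bond of ring B (tetralin numbering: C1 aryl-bearing, C9 on C2, C10 on C3). The feature exploited is C3: its two methylene neighbours, C4 (attached to ring-A carbon C4a) and C10 (attached to OH), trace back to the two enantiotopic CH2 groups of an oxetane substituted at its 3-position, and C4a sits para to the C7 oxygen. In one operation a chiral acid lets C4a open the oxetane, which closes ring B, creates C3 and releases C10–OH, already distinct from ester carbon C9. The precursor is a racemic α-(oxetan-3-yl) aroylacetate whose C7 hydroxyl is unmasked first, because a benzyloxy group wedged between two methoxy groups is twisted and donates poorly.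

Key step: step 7

Remarks before the steps (one line each):
- Abbreviations: TIPS = Si(iPr)3, Tf = SO2CF3, Bn = CH2Ph.
- The target is drawn as the free hydrogen sulfate, so the last step ends with proton exchange; in practice the compound would be stored as a salt.
- The sense of induction of the chiral acid in step 7 cannot be deduced beforehand; the enantiomer used is chosen so that (3S)-11 is formed.

Step 1
Reactants: 1 2,6-dimethoxyphenol
Product: 2 2-(benzyloxy)-1,3-dimethoxybenzene
Conditions: BnBr, K2CO3, DMF, 60 °C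
Reagents that add atoms: benzyl bromide, BrCc1ccccc1
Why: Williamson ether synthesis on the phenoxide; capping the oxygen steers the next formylation ortho to a methoxy group instead of para to the phenol.

Step 2
Reactants: 2 2-(benzyloxy)-1,3-dimethoxybenzene
Product: 4 3-(benzyloxy)-2,4-dimethoxybenzaldehyde, via iminium chloride 3 (not isolated)
Conditions: POCl3, DMF, 0 → 80 °C; then ice–water
Reagents that add atoms: N,N-dimethylformamide, CN(C)C=O; phosphoryl chloride, O=P(Cl)(Cl)Cl (chloride of 3 only); water, O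
Why: Vilsmeier–Haack formylation at the position ortho to one methoxy group and para to the other, the site known to react in 1,2,3-trialkoxybenzenes, followed by hydrolysis of the iminium salt.

Step 3
Reactants: 5 methyl 2-(oxetan-3-ylidene)acetate
Product: 6 methyl 2-(oxetan-3-yl)acetate
Conditions: H2 (1 atm), 10% Pd/C, MeOH, rt
Reagents that add atoms: none
Why: Catalytic hydrogenation of the conjugated exocyclic alkene; the oxetane ring is inert to these conditions.

Step 4
Reactants: 6 methyl 2-(oxetan-3-yl)acetate; 4 3-(benzyloxy)-2,4-dimethoxybenzaldehyde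
Product: 8 methyl 3-[3-(benzyloxy)-2,4-dimethoxyphenyl]-3-hydroxy-2-(oxetan-3-yl)propanoate (racemic mixture of diastereomers), via lithium ester enolate 7 (not isolated)
Conditions: LiN(iPr)2, THF, −78 °C; then 4, −78 °C; AcOH quench
Reagents that add atoms: lithium diisopropylamide, [Li+].CC(C)[N-]C(C)C (lithium of 7 only)
Why: Aldol addition of a lithium ester enolate to a non-enolisable aromatic aldehyde; the two new stereocentres need no control because one is oxidised away in step 5 and the other stays labile.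

Step 5
Reactants: 8 methyl 3-[3-(benzyloxy)-2,4-dimethoxyphenyl]-3-hydroxy-2-(oxetan-3-yl)propanoate
Product: 9 methyl 3-[3-(benzyloxy)-2,4-dimethoxyphenyl]-2-(oxetan-3-yl)-3-oxopropanoate (racemic, C2 labile)
Conditions: Dess–Martin periodinane, CH2Cl2, 0 °C → rt
Reagents that add atoms: none
Why: Dess–Martin oxidation of the benzylic secondary alcohol to the β-keto ester under near-neutral conditions that the oxetane tolerates.

Step 6
Reactants: 9 methyl 3-[3-(benzyloxy)-2,4-dimethoxyphenyl]-2-(oxetan-3-yl)-3-oxopropanoate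
Product: 10 methyl 3-(3-hydroxy-2,4-dimethoxyphenyl)-2-(oxetan-3-yl)-3-oxopropanoate (racemic, C2 labile)
Conditions: H2 (1 atm), 10% Pd/C, EtOAc, rt
Reagents that add atoms: none
Why: Hydrogenolysis of the benzyl aryl ether leaves oxetane, ketone and ester intact, and the freed C7–OH can lie in the ring plane and donate strongly to the para carbon C4a, which the twisted benzyloxy group could not.

Step 7
Reactants: 10 methyl 3-(3-hydroxy-2,4-dimethoxyphenyl)-2-(oxetan-3-yl)-3-oxopropanoate
Product: 11 methyl (3S)-7-hydroxy-3-(hydroxymethyl)-6,8-dimethoxy-1-oxo-1,2,3,4-tetrahydronaphthalene-2-carboxylate (C2 labile, keto/enol mixture)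
Conditions: [3,3'-(2,4,6-iPr3C6H2)2-BINOL]P(=O)NHSO2CF3 (10 mol %) of the appropriate handedness, toluene (0.02 M), 4 Å MS, 0 °C → rt
Reagents that add atoms: none
Why: Proposed new method: the chiral N-triflyl phosphoramide protonates the oxetane oxygen, and ring-A carbon C4a, para to the free C7 hydroxyl, attacks one of the two enantiotopic oxetane CH2 groups in an SN2-like Friedel–Crafts alkylation, after which the para-quinoid arenium ion loses the C4a proton, leaving the C4–C4a bond and the free C10–OH. The closest known reactions are chiral-phosphoric-acid-catalysed desymmetrising openings of 3-substituted oxetanes by tethered O, N or S nucleophiles and achiral Lewis-acid Friedel–Crafts openings of oxetanes by tethered arenes; an arene has not served as nucleophile in the enantioselective version. Ring B closes in a 6-exo-tet mode, the breaking C–O bond lying outside the new ring. C3 is set by the catalyst, whose confined ion pair is held at the oxetane oxygen and at the neighbouring β-keto ester (enol OH and carbonyl) and so decides which CH2 becomes C4, while C2 equilibrates through the enol under the acid (Curtin–Hammett), remains labile and is erased in step 9. The step needs C- over O-alkylation and attack by C4a instead of the innately more electron-rich C5: C5 cannot reach the oxetane, the free phenol makes C4a the most nucleophilic carbon that can, the hydrogen-bonded enol turns the C1 oxygen away from the oxetane, the methyl ester has no easy way to shed its alkyl group and form a lactone, and high dilution disfavours intermolecular alkylation.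

Step 8
Reactants: 11 methyl (3S)-7-hydroxy-3-(hydroxymethyl)-6,8-dimethoxy-1-oxo-1,2,3,4-tetrahydronaphthalene-2-carboxylate
Product: 12 methyl (3S)-6,8-dimethoxy-1-oxo-7-(TIPS-oxy)-3-[(TIPS-oxy)methyl]-1,2,3,4-tetrahydronaphthalene-2-carboxylate (C2 labile)
Conditions: iPr3SiCl, imidazole, DMAP (cat.), DMF, rt → 40 °C
Reagents that add atoms: chlorotriisopropylsilane, CC(C)[Si](Cl)(C(C)C)C(C)C
Why: Silyl ether formation at the primary alcohol and the phenol, run on crude 11 to forestall lactonisation of the γ-hydroxy ester; silyl groups are chosen over benzyl because they survive the hydrogenation of step 12.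

Step 9
Reactants: 12 methyl (3S)-6,8-dimethoxy-1-oxo-7-(TIPS-oxy)-3-[(TIPS-oxy)methyl]-1,2,3,4-tetrahydronaphthalene-2-carboxylate
Product: 13 methyl (3S)-6,8-dimethoxy-1-(trifluoromethylsulfonyloxy)-7-(TIPS-oxy)-3-[(TIPS-oxy)methyl]-3,4-dihydronaphthalene-2-carboxylate
Conditions: Tf2O, iPr2NEt, CH2Cl2, −78 → 0 °C
Reagents that add atoms: trifluoromethanesulfonic anhydride, O=S(=O)(OS(=O)(=O)C(F)(F)F)C(F)(F)F
Why: Enol triflate formation by O-sulfonylation of the cyclic β-keto ester activates C1 for arylation and turns the labile C2 into an sp2 carbon, so C3 is the only stereocentre.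

Step 10
Reactants: 14 2,6-dimethoxy-4-(4,4,5,5-tetramethyl-1,3,2-dioxaborolan-2-yl)phenol
Product: 15 [2,6-dimethoxy-4-(4,4,5,5-tetramethyl-1,3,2-dioxaborolan-2-yl)phenoxy]triisopropylsilane
Conditions: iPr3SiOTf, 2,6-lutidine, CH2Cl2, 0 °C → rt
Reagents that add atoms: triisopropylsilyl triflate, CC(C)[Si](OS(=O)(=O)C(F)(F)F)(C(C)C)C(C)C
Why: Silyl ether formation with the reactive silyl triflate, which a phenol flanked by two methoxy groups requires; the pinacol boronate is untouched.

Step 11
Reactants: 13 methyl (3S)-6,8-dimethoxy-1-(trifluoromethylsulfonyloxy)-7-(TIPS-oxy)-3-[(TIPS-oxy)methyl]-3,4-dihydronaphthalene-2-carboxylate; 15 [2,6-dimethoxy-4-(4,4,5,5-tetramethyl-1,3,2-dioxaborolan-2-yl)phenoxy]triisopropylsilane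
Product: 16 methyl (3S)-1-[3,5-dimethoxy-4-(TIPS-oxy)phenyl]-6,8-dimethoxy-7-(TIPS-oxy)-3-[(TIPS-oxy)methyl]-3,4-dihydronaphthalene-2-carboxylate
Conditions: Pd(PPh3)4 (5 mol %), K3PO4, 1,4-dioxane/H2O, 80 °C
Reagents that add atoms: none
Why: Suzuki–Miyaura coupling of an electron-poor β-triflyloxy enoate with an aryl boronate lacking ortho substituents; the mild phosphate base leaves C3 and the hindered aryl silyl ethers alone.

Step 12
Reactants: 16 methyl (3S)-1-[3,5-dimethoxy-4-(TIPS-oxy)phenyl]-6,8-dimethoxy-7-(TIPS-oxy)-3-[(TIPS-oxy)methyl]-3,4-dihydronaphthalene-2-carboxylate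
Product: 17 methyl (1R,2R,3S)-1-[3,5-dimethoxy-4-(TIPS-oxy)phenyl]-6,8-dimethoxy-7-(TIPS-oxy)-3-[(TIPS-oxy)methyl]-1,2,3,4-tetrahydronaphthalene-2-carboxylate (aryl, ester and C10 arm all cis)
Conditions: H2 (10 bar), 10% Pd/C, EtOAc, rt
Reagents that add atoms: none
Why: Heterogeneous catalytic hydrogenation should add both hydrogens syn to the face of C1=C2 opposite the C3 silyloxymethyl arm, which allylic strain with the C2 ester holds pseudoaxial, so the C1 aryl ends up cis to C10 (C1 = R) with C2 temporarily R.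

Step 13
Reactants: 17 methyl (1R,2R,3S)-1-[3,5-dimethoxy-4-(TIPS-oxy)phenyl]-6,8-dimethoxy-7-(TIPS-oxy)-3-[(TIPS-oxy)methyl]-1,2,3,4-tetrahydronaphthalene-2-carboxylate
Product: 18 methyl (1R,2S,3S)-1-[3,5-dimethoxy-4-(TIPS-oxy)phenyl]-6,8-dimethoxy-7-(TIPS-oxy)-3-[(TIPS-oxy)methyl]-1,2,3,4-tetrahydronaphthalene-2-carboxylate (ester trans to both neighbours)
Conditions: KOtBu (0.3 equiv), tBuOH/THF, rt
Reagents that add atoms: none
Why: Thermodynamic epimerisation through the ester enolate inverts C2, the only acidic centre, to the all-trans array in which all three substituents can be equatorial; the bulky alkoxide should spare the aryl silyl ethers.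

Step 14
Reactants: 18 methyl (1R,2S,3S)-1-[3,5-dimethoxy-4-(TIPS-oxy)phenyl]-6,8-dimethoxy-7-(TIPS-oxy)-3-[(TIPS-oxy)methyl]-1,2,3,4-tetrahydronaphthalene-2-carboxylate
Product: 19 [(1R,2S,3S)-1-[3,5-dimethoxy-4-(TIPS-oxy)phenyl]-6,8-dimethoxy-7-(TIPS-oxy)-3-[(TIPS-oxy)methyl]-1,2,3,4-tetrahydronaphthalen-2-yl]methanol
Conditions: LiAlH4, THF, 0 °C; aq NaOH work-up
Reagents that add atoms: none
Why: Ester reduction by LiAlH4 exposes C9–OH as the only free hydroxyl; silyl ethers and the three stereocentres are unaffected.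

Step 15
Reactants: 19 [(1R,2S,3S)-1-[3,5-dimethoxy-4-(TIPS-oxy)phenyl]-6,8-dimethoxy-7-(TIPS-oxy)-3-[(TIPS-oxy)methyl]-1,2,3,4-tetrahydronaphthalen-2-yl]methanol
Product: 20 pyridinium [(1R,2S,3S)-1-[3,5-dimethoxy-4-(TIPS-oxy)phenyl]-6,8-dimethoxy-7-(TIPS-oxy)-3-[(TIPS-oxy)methyl]-1,2,3,4-tetrahydronaphthalen-2-yl]methyl sulfate
Conditions: SO3·pyridine, pyridine, rt
Reagents that add atoms: sulfur trioxide–pyridine complex, [O-]S(=O)(=O)[n+]1ccccc1
Why: O-Sulfation of the single free primary alcohol with the SO3·pyridine complex gives the sulfate monoester as its pyridinium salt, no other nucleophilic site being exposed.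

Step 16
Reactants: 20 pyridinium [(1R,2S,3S)-1-[3,5-dimethoxy-4-(TIPS-oxy)phenyl]-6,8-dimethoxy-7-(TIPS-oxy)-3-[(TIPS-oxy)methyl]-1,2,3,4-tetrahydronaphthalen-2-yl]methyl sulfate
Product: 22 [(1R,2S,3S)-7-hydroxy-1-(4-hydroxy-3,5-dimethoxyphenyl)-3-(hydroxymethyl)-6,8-dimethoxy-1,2,3,4-tetrahydronaphthalen-2-yl]methyl hydrogen sulfate, via desilylated pyridinium sulfate 21 (not isolated)
Conditions: Bu4NF, AcOH, THF, 0 °C → rt; then Dowex 50WX8 (H+ form), MeOH/H2O, 0 °C
Reagents that add atoms: none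
Why: Fluoride-mediated desilylation removes the three silyl groups without touching the sulfate monoester anion, and cation exchange on the acidic resin should deliver the hydrogen sulfate with no stereocentre involved.

Compound list
1 | 2,6-dimethoxyphenol | COc1cccc(OC)c1O | starting material
2 | 2-(benzyloxy)-1,3-dimethoxybenzene | COc1cccc(OC)c1OCc1ccccc1 | intermediate
3 | [3-(benzyloxy)-2,4-dimethoxyphenyl]methylidene(dimethyl)iminium chloride | COc1ccc(C=[N+](C)C)c(OC)c1OCc1ccccc1.[Cl-] | intermediate (not isolated)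
4 | 3-(benzyloxy)-2,4-dimethoxybenzaldehyde | COc1ccc(C=O)c(OC)c1OCc1ccccc1 | intermediate
5 | methyl 2-(oxetan-3-ylidene)acetate | COC(=O)C=C1COC1 | starting material
6 | methyl 2-(oxetan-3-yl)acetate | COC(=O)CC1COC1 | intermediate
7 | lithium enolate of methyl 2-(oxetan-3-yl)acetate | [Li+].COC([O-])=CC1COC1 | intermediate (not isolated)
8 | methyl 3-[3-(benzyloxy)-2,4-dimethoxyphenyl]-3-hydroxy-2-(oxetan-3-yl)propanoate, racemic diastereomer mixture | COC(=O)C(C1COC1)C(O)c1ccc(OC)c(OCc2ccccc2)c1OC | intermediate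
9 | methyl 3-[3-(benzyloxy)-2,4-dimethoxyphenyl]-2-(oxetan-3-yl)-3-oxopropanoate, racemic | COC(=O)C(C1COC1)C(=O)c1ccc(OC)c(OCc2ccccc2)c1OC | intermediate
10 | methyl 3-(3-hydroxy-2,4-dimethoxyphenyl)-2-(oxetan-3-yl)-3-oxopropanoate, racemic (precursor of the key step) | COC(=O)C(C1COC1)C(=O)c1ccc(OC)c(O)c1OC | intermediate
11 | methyl (3S)-7-hydroxy-3-(hydroxymethyl)-6,8-dimethoxy-1-oxo-1,2,3,4-tetrahydronaphthalene-2-carboxylate, C2 undefined (product of the key step) | COC(=O)C1C(=O)c2c(OC)c(O)c(OC)cc2C[C@@H]1CO | intermediate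
12 | methyl (3S)-6,8-dimethoxy-1-oxo-7-(triisopropylsilyloxy)-3-[(triisopropylsilyloxy)methyl]-1,2,3,4-tetrahydronaphthalene-2-carboxylate, C2 undefined | COC(=O)C1C(=O)c2c(OC)c(O[Si](C(C)C)(C(C)C)C(C)C)c(OC)cc2C[C@@H]1CO[Si](C(C)C)(C(C)C)C(C)C | intermediate
13 | methyl (3S)-6,8-dimethoxy-1-(trifluoromethylsulfonyloxy)-7-(triisopropylsilyloxy)-3-[(triisopropylsilyloxy)methyl]-3,4-dihydronaphthalene-2-carboxylate | COC(=O)C1=C(OS(=O)(=O)C(F)(F)F)c2c(OC)c(O[Si](C(C)C)(C(C)C)C(C)C)c(OC)cc2C[C@@H]1CO[Si](C(C)C)(C(C)C)C(C)C | intermediate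
14 | 2,6-dimethoxy-4-(4,4,5,5-tetramethyl-1,3,2-dioxaborolan-2-yl)phenol | COc1cc(B2OC(C)(C)C(C)(C)O2)cc(OC)c1O | starting material
15 | [2,6-dimethoxy-4-(4,4,5,5-tetramethyl-1,3,2-dioxaborolan-2-yl)phenoxy]triisopropylsilane | COc1cc(B2OC(C)(C)C(C)(C)O2)cc(OC)c1O[Si](C(C)C)(C(C)C)C(C)C | intermediate
16 | methyl (3S)-1-[3,5-dimethoxy-4-(triisopropylsilyloxy)phenyl]-6,8-dimethoxy-7-(triisopropylsilyloxy)-3-[(triisopropylsilyloxy)methyl]-3,4-dihydronaphthalene-2-carboxylate | COC(=O)C1=C(c2cc(OC)c(O[Si](C(C)C)(C(C)C)C(C)C)c(OC)c2)c2c(OC)c(O[Si](C(C)C)(C(C)C)C(C)C)c(OC)cc2C[C@@H]1CO[Si](C(C)C)(C(C)C)C(C)C | intermediate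
17 | methyl (1R,2R,3S)-1-[3,5-dimethoxy-4-(triisopropylsilyloxy)phenyl]-6,8-dimethoxy-7-(triisopropylsilyloxy)-3-[(triisopropylsilyloxy)methyl]-1,2,3,4-tetrahydronaphthalene-2-carboxylate (all-cis) | COc1cc([C@@H]2c3c(cc(OC)c(O[Si](C(C)C)(C(C)C)C(C)C)c3OC)C[C@H](CO[Si](C(C)C)(C(C)C)C(C)C)[C@@H]2C(=O)OC)cc(OC)c1O[Si](C(C)C)(C(C)C)C(C)C | intermediate
18 | methyl (1R,2S,3S)-1-[3,5-dimethoxy-4-(triisopropylsilyloxy)phenyl]-6,8-dimethoxy-7-(triisopropylsilyloxy)-3-[(triisopropylsilyloxy)methyl]-1,2,3,4-tetrahydronaphthalene-2-carboxylate (all-trans) | COc1cc([C@@H]2c3c(cc(OC)c(O[Si](C(C)C)(C(C)C)C(C)C)c3OC)C[C@H](CO[Si](C(C)C)(C(C)C)C(C)C)[C@H]2C(=O)OC)cc(OC)c1O[Si](C(C)C)(C(C)C)C(C)C | intermediate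
19 | [(1R,2S,3S)-1-[3,5-dimethoxy-4-(triisopropylsilyloxy)phenyl]-6,8-dimethoxy-7-(triisopropylsilyloxy)-3-[(triisopropylsilyloxy)methyl]-1,2,3,4-tetrahydronaphthalen-2-yl]methanol | COc1cc([C@@H]2c3c(cc(OC)c(O[Si](C(C)C)(C(C)C)C(C)C)c3OC)C[C@H](CO[Si](C(C)C)(C(C)C)C(C)C)[C@H]2CO)cc(OC)c1O[Si](C(C)C)(C(C)C)C(C)C | intermediate
20 | pyridinium [(1R,2S,3S)-1-[3,5-dimethoxy-4-(triisopropylsilyloxy)phenyl]-6,8-dimethoxy-7-(triisopropylsilyloxy)-3-[(triisopropylsilyloxy)methyl]-1,2,3,4-tetrahydronaphthalen-2-yl]methyl sulfate | COc1cc([C@@H]2c3c(cc(OC)c(O[Si](C(C)C)(C(C)C)C(C)C)c3OC)C[C@H](CO[Si](C(C)C)(C(C)C)C(C)C)[C@H]2COS(=O)(=O)[O-])cc(OC)c1O[Si](C(C)C)(C(C)C)C(C)C.c1cc[nH+]cc1 | intermediate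
21 | pyridinium [(1R,2S,3S)-7-hydroxy-1-(4-hydroxy-3,5-dimethoxyphenyl)-3-(hydroxymethyl)-6,8-dimethoxy-1,2,3,4-tetrahydronaphthalen-2-yl]methyl sulfate | COc1cc([C@@H]2c3c(cc(OC)c(O)c3OC)C[C@H](CO)[C@H]2COS(=O)(=O)[O-])cc(OC)c1O.c1cc[nH+]cc1 | intermediate (not isolated)
22 | [(1R,2S,3S)-7-hydroxy-1-(4-hydroxy-3,5-dimethoxyphenyl)-3-(hydroxymethyl)-6,8-dimethoxy-1,2,3,4-tetrahydronaphthalen-2-yl]methyl hydrogen sulfate | COc1cc([C@@H]2c3c(cc(OC)c(O)c3OC)C[C@H](CO)[C@H]2COS(=O)(=O)O)cc(OC)c1O | target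

Total step count: 16. Longest linear sequence: 14 steps (1, 2, 4 to 9, 11 to 16).

Steps most likely to fail

Step 7 (the proposed new method). The acid may fail to tell the two enantiotopic oxetane CH2 groups apart, or may be too weak to open the oxetane. Oxygen alkylation by the C1 carbonyl may also outrun attack by C4a. The fallback sets out from 10, uses known chemistry only, and obtains the stereocentre by resolution instead of catalyst control. An achiral Lewis acid, Sc(OTf)3 in CH2Cl2, with hexafluoroisopropanol as co-solvent if more activation is needed, should effect the known Friedel–Crafts opening of an oxetane by a tethered arene. No background reaction has to be suppressed here, so harsher activation is permitted. The product would be racemic methyl 7-hydroxy-3-(hydroxymethyl)-6,8-dimethoxy-1-oxotetralin-2-carboxylate F1. Silylation as in step 8 should give the racemic bis(triisopropylsilyl) ether F2, and triflation as in step 9 the racemic enol triflate F3. F3 has C3 as its only stereocentre and no tautomers, so it would be resolved by preparative supercritical-fluid chromatography on a cellulose-based chiral stationary phase. The (3S) enantiomer is 13, where the route is rejoined.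

Step 12. Hydrogen may not reach the tetrasubstituted, peri-hindered C1=C2 bond on the catalyst surface, or it may add to both faces. The fallback sets out from 16 and replaces surface hydrogenation by electron-transfer conjugate reduction with Mg turnings in MeOH. C1 should be protonated anti to the pseudoaxial C3 arm, and the magnesium enolate, equilibrating under Mg(OMe)2, should settle as the trans ester. The sequence would then arrive directly at 18, merging steps 12 and 13, and no new compound is made.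

Step 13. The alkoxide may strip the phenolic silyl ethers before C2 has equilibrated, or equilibration may stop short. The fallback sets out from 17 and moves the epimerisation to the aldehyde stage, where an amine base suffices. LiAlH4 should give the all-cis alcohol [(1R,2R,3S)-1-[3,5-dimethoxy-4-(triisopropylsilyloxy)phenyl]-6,8-dimethoxy-7-(triisopropylsilyloxy)-3-[(triisopropylsilyloxy)methyl]tetralin-2-yl]methanol F4. Dess–Martin periodinane should give the all-cis aldehyde, the (1R,2R,3S)-tetralin-2-carbaldehyde F5. DBU in CH2Cl2 should equilibrate the acidic aldehyde α-centre to the all-trans (1R,2S,3S)-tetralin-2-carbaldehyde F6. NaBH4 in MeOH would reduce F6 to 19, where the route is rejoined.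

Further compounds
F1 | step 7 | racemic methyl 7-hydroxy-3-(hydroxymethyl)-6,8-dimethoxy-1-oxo-1,2,3,4-tetrahydronaphthalene-2-carboxylate | COC(=O)C1C(=O)c2c(OC)c(O)c(OC)cc2CC1CO
F2 | step 7 | racemic methyl 6,8-dimethoxy-1-oxo-7-(triisopropylsilyloxy)-3-[(triisopropylsilyloxy)methyl]-1,2,3,4-tetrahydronaphthalene-2-carboxylate | COC(=O)C1C(=O)c2c(OC)c(O[Si](C(C)C)(C(C)C)C(C)C)c(OC)cc2CC1CO[Si](C(C)C)(C(C)C)C(C)C
F3 | step 7 | racemic methyl 6,8-dimethoxy-1-(trifluoromethylsulfonyloxy)-7-(triisopropylsilyloxy)-3-[(triisopropylsilyloxy)methyl]-3,4-dihydronaphthalene-2-carboxylate | COC(=O)C1=C(OS(=O)(=O)C(F)(F)F)c2c(OC)c(O[Si](C(C)C)(C(C)C)C(C)C)c(OC)cc2CC1CO[Si](C(C)C)(C(C)C)C(C)C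
F0 | step 12 | none | none
F4 | step 13 | [(1R,2R,3S)-1-[3,5-dimethoxy-4-(triisopropylsilyloxy)phenyl]-6,8-dimethoxy-7-(triisopropylsilyloxy)-3-[(triisopropylsilyloxy)methyl]-1,2,3,4-tetrahydronaphthalen-2-yl]methanol | COc1cc([C@@H]2c3c(cc(OC)c(O[Si](C(C)C)(C(C)C)C(C)C)c3OC)C[C@H](CO[Si](C(C)C)(C(C)C)C(C)C)[C@@H]2CO)cc(OC)c1O[Si](C(C)C)(C(C)C)C(C)C
F5 | step 13 | (1R,2R,3S)-1-[3,5-dimethoxy-4-(triisopropylsilyloxy)phenyl]-6,8-dimethoxy-7-(triisopropylsilyloxy)-3-[(triisopropylsilyloxy)methyl]-1,2,3,4-tetrahydronaphthalene-2-carbaldehyde | COc1cc([C@@H]2c3c(cc(OC)c(O[Si](C(C)C)(C(C)C)C(C)C)c3OC)C[C@H](CO[Si](C(C)C)(C(C)C)C(C)C)[C@@H]2C=O)cc(OC)c1O[Si](C(C)C)(C(C)C)C(C)C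
F6 | step 13 | (1R,2S,3S)-1-[3,5-dimethoxy-4-(triisopropylsilyloxy)phenyl]-6,8-dimethoxy-7-(triisopropylsilyloxy)-3-[(triisopropylsilyloxy)methyl]-1,2,3,4-tetrahydronaphthalene-2-carbaldehyde | COc1cc([C@@H]2c3c(cc(OC)c(O[Si](C(C)C)(C(C)C)C(C)C)c3OC)C[C@H](CO[Si](C(C)C)(C(C)C)C(C)C)[C@H]2C=O)cc(OC)c1O[Si](C(C)C)(C(C)C)C(C)C
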